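The numbers in the tables are calculated for an exercise, and the scatter is random.

The constants of this flask are hidden, so two chemists argue from Thursday's curve of J.

- Thursday's: G 1.1 M; Q 1.1 equiv; run made earlier
- flask: G 0.80 M; Q 1.10 equiv; time 2.5 h; volume of the second phase over the first 0.50

Thursday's run (percent of the G charged)

| time / min | J / % |
|---|---|
| 5.00 | 12.0 |
| 15.0 | 34.1 |
| 25.0 | 48.4 |
| 40.0 | 62.1 |
| 50.0 | 67.2 |
| 80.0 | 73.8 |
| 90.0 | 74.5 |

(each reading ± 0.5 percentage points)

- in the second phase: Q; everything else is in the first
- charges count per volume of the first phase; a concentration in a rate is the amount of a species over the volume of its own phase; every rate counts per litre of the first phase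
- what may be going on: L <-> Q; G + L -> J; J <-> D; 2 L -> Z
- the earlier runs hold the two phases in the same ratio of volumes as the flask asked about

- the J standing at 2.5 h, as a percentage of the G charged
- the change that raises the amount of J at 2.5 h, in percent of the G charged most ("none" if none brings more than 2 percentage points) (west / south-west / none)
- amount of J at 2.5 h, in percent of the G charged, after west

The first chemist holds a supply view. Thursday's last reading leaves 25.5% of the G charged outside J, and Q was charged at a mere 1.1 equiv. So she expects more Q to lift J.

The second chemist holds a ceiling view, thermodynamic control in the usual term: J settles against D, and the curve closes on a fixed height. The slopes on either side of the reading at 50.0 min give a decay rate of 0.0420 min⁻¹. That rate puts the ceiling at 76.4%, a reading with the scatter of its points.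

Her rule concerns the gap between J and that ceiling. On Thursday's clock the gap shrinks to 2 percentage points, the least gain worth having, at 86.3 min. This is the crossing time: before it supply holds J down, after it the ceiling does.

I side with her. The flask has the same equivalents at lower strength, and one run cannot show how the clock moves with strength. So I take two cases: Thursday's pace, and a clock slowed by the whole ratio of strengths, 1.38. The flask's crossing then falls at 1.44 h or at 1.98 h, both earlier than 2.5 h. On the slower clock the gap left at 2.5 h is 0.77 points, less than 2 points. I commit to J of 75.6% and to no useful change.

The forecast gives 74.5%, west and 80%, on the grounds that “Doubling Q finishes off the remaining G, giving about 80%.”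

The flask gives 75.5% and the answer none, with 75.9% after west.

    L ⇌ Q, rate k1*([L] - [Q]/K1) per volume of the first phase (partition coefficient = 0.600, kL = 0.0127 min⁻¹)
    G + L → J (k = 0.579 M⁻¹ min⁻¹)
    J ⇌ D (K = 0.318, k = 0.0983 min⁻¹)
    2 L → Z (k = 0.0121 M⁻¹ min⁻¹)

West adds 0.36 points, less than my gap, and south-west adds 0.19 points. The neighbouring flask, charged at 0.20 M, is the supply view's region. Its crossing stands at 1.44 h at Thursday's pace and at 7.91 h on the fully slowed clock, and 2.5 h lies between them. So the two cases leave its side of the crossing open. That neighbouring flask shows a gap of 5 points, above 2 points. It stands at J 71.4%, with 5.9% of its G left.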